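**Retrosynthetic overview**
1. Target 20 ⇐ benzyl ester 19 (hydrogenolysis) ⇐ phenol 18 (selective O-methylation of the only phenol that is not hydrogen-bonded to an ester carbonyl).
2. Key disconnection (new step): the depside C(=O)–O bond and all of ring A (the acyl ring) of 18 ⇐ phenol 14 + diketo-dioxinone 9, by acylketene capture at the phenol oxygen followed by aldol aromatization.
3. Ring B (the benzoic acid ring) as benzyl ester 14 ⇐ benzodioxinone 11 + benzyl alcohol 12 (alkoxide opening); 11 ⇐ the same diketo-dioxinone 9 by amine-mediated aldol aromatization at room temperature.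
4. 9 ⇐ keto-dioxinone 4 + Weinreb amide 7 (dianion acylation); 4 ⇐ dioxinone 1 + acetyl chloride 2.
5. Ring order: ring B is formed first (step 4); ring A is then built directly on the 4-oxygen of ring B (step 6).

Assumption: the target has no stereocentre and is achiral, so there is no enantiomer to select; the route delivers the single constitutional isomer drawn.

**Route**

Step 1
Reactants: 1 2,2,6-trimethyl-4H-1,3-dioxin-4-one; 2 acetyl chloride
Product: 4 2,2-dimethyl-6-(2-oxopropyl)-4H-1,3-dioxin-4-one, via lithium dienolate 3 (not isolated)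
Conditions: 1 (2 equiv), LiN(SiMe3)2 (2 equiv), THF, −78 °C; then 2 (1 equiv), −78 °C; aq HCl quench (excess 1 recovered)
Reagents that add atoms: none
Why: γ-Deprotonation of the vinylogous ester gives the dienolate, which is C-acylated at its terminal carbon by the acid chloride, while the second equivalent of dienolate takes up the proton of the more acidic β-keto product (crossed Claisen-type enolate C-acylation).

Step 2
Reactants: 5 octanoyl chloride; 6 N,O-dimethylhydroxylamine hydrochloride
Product: 7 N-methoxy-N-methyloctanamide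
Conditions: K2CO3 (2.5 equiv), H2O/EtOAc, 0 °C→rt
Reagents that add atoms: none
Why: Schotten–Baumann N-acylation of the liberated hydroxylamine by the acid chloride gives the Weinreb amide cleanly.

Step 3
Reactants: 4 2,2-dimethyl-6-(2-oxopropyl)-4H-1,3-dioxin-4-one; 7 N-methoxy-N-methyloctanamide
Product: 9 6-(2,4-dioxoundecyl)-2,2-dimethyl-4H-1,3-dioxin-4-one, via dilithium dianion 8 (not isolated)
Conditions: LiN(i-Pr)2 (2.2 equiv), THF, −78 °C; then 7 (1.1 equiv), −78→−20 °C; aq HCl quench
Reagents that add atoms: none
Why: The dianion reacts at its more basic terminal carbon with the Weinreb amide, whose chelated tetrahedral adduct prevents over-addition and releases the tricarbonyl chain only on acidic quench (Weinreb ketone synthesis applied to a 1,3-dicarbonyl dianion).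

Step 4
Reactants: 9 6-(2,4-dioxoundecyl)-2,2-dimethyl-4H-1,3-dioxin-4-one
Product: 11 5-heptyl-7-hydroxy-2,2-dimethyl-4H-1,3-benzodioxin-4-one, via aldol adduct 10 (not isolated)
Conditions: Et3N (2 equiv), CH2Cl2, 0 °C→rt, 16 h; then 1 M aq HCl
Reagents that add atoms: none
Why: The amine generates the extended enolate of the dioxinone, whose C5 adds to the distal heptyl ketone to close the six-membered ring, and loss of water from adduct 10 is driven by aromatization to the acetonide-protected resorcylate (intramolecular vinylogous aldol condensation and aromatization, with the dioxinone ring left intact).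

Step 5
Reactants: 11 5-heptyl-7-hydroxy-2,2-dimethyl-4H-1,3-benzodioxin-4-one; 12 benzyl alcohol
Product: 14 benzyl 2,4-dihydroxy-6-heptylbenzoate, via sodium benzyloxide 13 (not isolated)
Conditions: 12 (6 equiv), NaH (3.5 equiv), THF, 0 °C, 20 min; then 11, 0→50 °C, 6 h; 1 M aq HCl
Reagents that add atoms: none
Why: The alkoxide adds to the ester-type carbonyl of the benzodioxinone, the ring opens and the hemiketal oxide loses acetone, giving the benzyl salicylate with both phenols free (nucleophilic acyl substitution, transesterification of a benzodioxinone).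

Step 6
Reactants: 14 benzyl 2,4-dihydroxy-6-heptylbenzoate; 9 6-(2,4-dioxoundecyl)-2,2-dimethyl-4H-1,3-dioxin-4-one
Product: 18 benzyl 6-heptyl-4-[(6-heptyl-2,4-dihydroxybenzoyl)oxy]-2-hydroxybenzoate, via acylketene 15 (not isolated), via aryl triketo ester 16 (not isolated), via aryl aldol adduct 17 (not isolated)
Conditions: 14 (2.0 equiv, 0.5 M), 9 (1.0 equiv), PhMe, 110 °C, 45 min; cool, CH2Cl2, Et3N (2 equiv), 0 °C→rt; then CF3CO2H, rt (excess 14 recovered)
Reagents that add atoms: none
Why: Proposed new method: a depside ester is made by building the acyl ring on the phenol oxygen. Thermal retro-hetero-Diels–Alder loss of acetone from 9 gives the acylketene, which should add the O–H of the only non-chelated phenol of 14 (the 4-OH; the 2-OH is locked in a hydrogen bond to the benzyl ester) through the usual six-membered pseudopericyclic transition state, and a high phenol concentration is used to outrun closure of the ketene on its own enol oxygen. The resulting aryl β-keto ester is more C–H acidic at C2 than an alkyl ester, so a non-nucleophilic amine in aprotic solvent should trigger the C2-to-C7 aldol closure known for alkyl triketo esters without an alkoxide that could cleave the aryl ester, and acid then dehydrates adduct 17 to the aromatic ring. The closest known reaction type is acylketene capture by aliphatic alcohols followed by aldol aromatization; a hindered, electron-poor resorcylate phenol as the trap and an aryl (depside) ester as the product have not been shown.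

Step 7
Reactants: 18 benzyl 6-heptyl-4-[(6-heptyl-2,4-dihydroxybenzoyl)oxy]-2-hydroxybenzoate
Product: 19 benzyl 6-heptyl-4-[(6-heptyl-2-hydroxy-4-methoxybenzoyl)oxy]-2-hydroxybenzoate
Conditions: MeI (1.1 equiv), K2CO3 (1.1 equiv), acetone, rt
Reagents that add atoms: iodomethane (MeI), CI
Why: The 4-OH of ring A is the only phenol not hydrogen-bonded to an ortho ester carbonyl, so it is the most acidic and nucleophilic and is alkylated selectively with one equivalent of base and iodomethane (Williamson ether synthesis).

Step 8
Reactants: 19 benzyl 6-heptyl-4-[(6-heptyl-2-hydroxy-4-methoxybenzoyl)oxy]-2-hydroxybenzoate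
Product: 20 6-heptyl-4-[(6-heptyl-2-hydroxy-4-methoxybenzoyl)oxy]-2-hydroxybenzoic acid
Conditions: H2 (1 atm), 10% Pd/C, EtOAc, rt
Reagents that add atoms: none
Why: Catalytic hydrogenolysis cleaves the benzylic C–O bond of the benzyl ester while the aryl depside ester, the methyl ether and both arenes are inert at 1 atm.

**Compound list**
1 | 2,2,6-trimethyl-4H-1,3-dioxin-4-one | CC1=CC(=O)OC(C)(C)O1 | starting material
2 | acetyl chloride | CC(=O)Cl | starting material
3 | lithium 2,2-dimethyl-6-methylidene-6H-1,3-dioxin-4-olate (lithium dienolate of 1) | [Li+].[O-]C1=CC(=C)OC(C)(C)O1 | intermediate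
4 | 2,2-dimethyl-6-(2-oxopropyl)-4H-1,3-dioxin-4-one | CC(=O)CC1=CC(=O)OC(C)(C)O1 | intermediate
5 | octanoyl chloride | CCCCCCCC(=O)Cl | starting material
6 | N,O-dimethylhydroxylamine hydrochloride | CNOC.Cl | starting material
7 | N-methoxy-N-methyloctanamide | CCCCCCCC(=O)N(C)OC | intermediate
8 | dilithium 2,2-dimethyl-6-(2-oxidoprop-2-en-1-ylidene)-6H-1,3-dioxin-4-olate (dianion of 4) | [Li+].[Li+].C=C([O-])C=C1C=C([O-])OC(C)(C)O1 | intermediate
9 | 6-(2,4-dioxoundecyl)-2,2-dimethyl-4H-1,3-dioxin-4-one | CCCCCCCC(=O)CC(=O)CC1=CC(=O)OC(C)(C)O1 | intermediate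
10 | 5-heptyl-5-hydroxy-2,2-dimethyl-5,6-dihydro-4H-1,3-benzodioxine-4,7(8H)-dione (racemic aldol adduct) | CCCCCCCC1(O)CC(=O)CC2=C1C(=O)OC(C)(C)O2 | intermediate
11 | 5-heptyl-7-hydroxy-2,2-dimethyl-4H-1,3-benzodioxin-4-one | CCCCCCCc1cc(O)cc2OC(C)(C)OC(=O)c12 | intermediate
12 | benzyl alcohol | OCc1ccccc1 | starting material
13 | sodium benzyloxide | [Na+].[O-]Cc1ccccc1 | intermediate
14 | benzyl 2,4-dihydroxy-6-heptylbenzoate | CCCCCCCc1cc(O)cc(O)c1C(=O)OCc1ccccc1 | intermediate
15 | tetradec-1-ene-1,3,5,7-tetrone (acylketene) | CCCCCCCC(=O)CC(=O)CC(=O)C=C=O | intermediate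
16 | benzyl 6-heptyl-2-hydroxy-4-[(3,5,7-trioxotetradecanoyl)oxy]benzoate | CCCCCCCC(=O)CC(=O)CC(=O)CC(=O)Oc1cc(O)c(C(=O)OCc2ccccc2)c(CCCCCCC)c1 | intermediate
17 | benzyl 6-heptyl-4-[(2-heptyl-2-hydroxy-4,6-dioxocyclohexane-1-carbonyl)oxy]-2-hydroxybenzoate (racemic diastereomer mixture) | CCCCCCCC1(O)CC(=O)CC(=O)C1C(=O)Oc1cc(O)c(C(=O)OCc2ccccc2)c(CCCCCCC)c1 | intermediate
18 | benzyl 6-heptyl-4-[(6-heptyl-2,4-dihydroxybenzoyl)oxy]-2-hydroxybenzoate | CCCCCCCc1cc(OC(=O)c2c(O)cc(O)cc2CCCCCCC)cc(O)c1C(=O)OCc1ccccc1 | intermediate
19 | benzyl 6-heptyl-4-[(6-heptyl-2-hydroxy-4-methoxybenzoyl)oxy]-2-hydroxybenzoate | CCCCCCCc1cc(OC(=O)c2c(O)cc(OC)cc2CCCCCCC)cc(O)c1C(=O)OCc1ccccc1 | intermediate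
20 | 6-heptyl-4-[(6-heptyl-2-hydroxy-4-methoxybenzoyl)oxy]-2-hydroxybenzoic acid | CCCCCCCc1cc(OC(=O)c2c(O)cc(OC)cc2CCCCCCC)cc(O)c1C(=O)O | target

**Totals**
Total step count: 8. Longest linear sequence: 7 steps (steps 1, 3, 4, 5, 6, 7, 8); step 2 is a one-step side branch.

**Three steps most likely to fail**

Step 6 (the proposed new step). The phenol of 14 is electron-poor and may capture the acylketene too slowly, so that the ketene closes on its own enol oxygen to a 4-hydroxy-2-pyranone. The aryl triketo ester 16 also carries a good phenoxide leaving group, so it may lactonize or undergo Claisen closure with loss of 14 instead of the aldol. The fallback uses known chemistry, sets out from 14 and comes back to the route at 19, bypassing step 7. Compound 14 is methylated at its free 4-OH (MeI, K2CO3, acetone, rt) to give benzyl 6-heptyl-2-hydroxy-4-methoxybenzoate F1. Hydrogenolysis (H2, 10% Pd/C, EtOAc) gives 6-heptyl-2-hydroxy-4-methoxybenzoic acid F2. This acid is activated with trifluoroacetic anhydride in toluene as 6-heptyl-2-hydroxy-4-methoxybenzoic trifluoroacetic anhydride F3, which acylates a second portion of 14 at its non-chelated 4-OH to give 19.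

Step 5. The phenol of 11 is deprotonated first, and the resulting phenoxide lies para to the ring carbon that carries the carbonyl, so benzyloxide may add to that carbonyl only sluggishly. The fallback sets out from 9 and comes back at 14, replacing steps 4 and 5 by ketene capture with the alcohol. Compound 9 is heated with benzyl alcohol 12 (1.5 equiv) in toluene at 110 °C; acetone is lost and acylketene 15 is trapped as benzyl 3,5,7-trioxotetradecanoate F4. Cs2CO3 in i-PrOH/CH2Cl2 at rt closes it to the aldol adduct benzyl 2-heptyl-2-hydroxy-4,6-dioxocyclohexane-1-carboxylate F5, and aq HCl dehydrates this to 14.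

Step 3. The dianion can be quenched by proton transfer or O-acylated, and product 9 is sensitive, aromatizing to benzodioxinone 11 on base or prolonged contact with silica. The fallback sets out from 4 and comes back at 9, replacing acylation by aldol addition and oxidation. Dianion 8 is generated as before and treated with octanal at −78 °C to give racemic 6-(4-hydroxy-2-oxoundecyl)-2,2-dimethyl-4H-1,3-dioxin-4-one F6. Oxidation with Dess–Martin periodinane (NaHCO3, CH2Cl2, 0 °C) gives 9.

**Further compounds**
F1 | step 6 | benzyl 6-heptyl-2-hydroxy-4-methoxybenzoate | CCCCCCCc1cc(OC)cc(O)c1C(=O)OCc1ccccc1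
F2 | step 6 | 6-heptyl-2-hydroxy-4-methoxybenzoic acid | CCCCCCCc1cc(OC)cc(O)c1C(=O)O
F3 | step 6 | 6-heptyl-2-hydroxy-4-methoxybenzoic trifluoroacetic anhydride | CCCCCCCc1cc(OC)cc(O)c1C(=O)OC(=O)C(F)(F)F
F4 | step 5 | benzyl 3,5,7-trioxotetradecanoate | CCCCCCCC(=O)CC(=O)CC(=O)CC(=O)OCc1ccccc1
F5 | step 5 | benzyl 2-heptyl-2-hydroxy-4,6-dioxocyclohexane-1-carboxylate (racemic diastereomer mixture) | CCCCCCCC1(O)CC(=O)CC(=O)C1C(=O)OCc1ccccc1
F6 | step 3 | 6-(4-hydroxy-2-oxoundecyl)-2,2-dimethyl-4H-1,3-dioxin-4-one (racemic) | CCCCCCCC(O)CC(=O)CC1=CC(=O)OC(C)(C)O1
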